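In Monday's run starting material is down to 71.4% after 6.00 min, a half-life of 0.206 h at the coupling partner charge that the flask below shares.

| flask | starting material | coupling partner | second reagent | remark | time |
|---|---|---|---|---|---|
| Tuesday's | 0.18 M | 0.407 M | 0.296 M | run made earlier |  |
| Monday's | 0.28 M | 0.407 M | 0.296 M | run made earlier |  |
| flask | 0.37 M | 0.407 M | 0.296 M |  | 1.5 h |

| run | time / min | product / % | crystals / % | starting material / % |
|---|---|---|---|---|
| Tuesday's | 8.00 | 0.6 | 0 | 63.6 |
| Tuesday's | 12.0 | 1.6 | 0 | 50.5 |
| Tuesday's | 20.0 | 4.0 | 0 | 33.5 |
| Tuesday's | 30.0 | 7.3 | 2.0 | 24.4 |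
| Tuesday's | 50.0 | 15.6 | 0.2 | 11.4 |
| Tuesday's | 80.0 | 28.8 | 1.4 | 4.8 |
| Tuesday's | 120 | 39.6 | 0.9 | 3.0 |
| Monday's | 6.00 | 0 | 0 | 71.4 |
| Monday's | 15.0 | 3.0 | 0 | 47.4 |
| Monday's | 30.0 | 9.9 | 0.7 | 27.3 |
| Monday's | 50.0 | 15.1 | 0 | 14.3 |
| Monday's | 60.0 | 20.0 | 0 | 12.9 |
| Monday's | 80.0 | 27.4 | 0 | 7.6 |
| Monday's | 120 | 36.3 | 8.1 | 3.0 |

(each reading ± 1 percentage point)

- product is meant together with its crystals
- solid, in amounts per volume of the solution: crystals
- reactions considered so far: second reagent + intermediate -> product; starting material + coupling partner -> intermediate; crystals <-> product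

- product and crystals together at 1.5 h, in percent of the starting material charged
- concentration of product in solution at 1.5 h, in percent of saturation

You need a second time to set against that one. Product forms at a rate proportional to second reagent times intermediate, and while second reagent stays near its charge, intermediate decays pseudo-first-order. Percentages should then ignore the starting material charged, and at 80.0 min Tuesday's and Monday's runs read 28.8% and 27.4% product. From 30.0 min to 80.0 min on Monday, product with crystals rose 17 percentage points, with about 63.5% as intermediate and the second reagent at about 0.243 M. That gives 1.79 h as the second-step half-life, the time intermediate takes to halve at charged second reagent. This step is slower than the first by a factor of 8.69, so it is the rate-limiting step. My own reckoning runs Monday's pace from 0.206 h to 1.5 h and gives 26.1% for the flask.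

The forecast is higher than mine, at 28% and 100% of saturation: “The flask therefore sits near saturation, possibly slightly supersaturated or just starting to crystallise.”

The flask gives 25.5% and 106% of saturation.

    second reagent + intermediate → product (k = 3.40 × 10⁻⁴ M⁻¹ s⁻¹)
    starting material + coupling partner → intermediate (k = 0.00260 M⁻¹ s⁻¹)
    crystals ⇌ product, rate k3*(cs3 - [product]) while solid is left; crystals form when [product] > cs3 (solubility = 0.0750 M, k = 0.00360 s⁻¹)

The flask is not at rest: 1.5 h is 0.838 of the half-life you read from Monday's run, with 62.7% as intermediate. At 15.0 h, product and crystals reach 74.2%, against the 80.0% the charges allow, and 25.7% is still intermediate. With 0.12 M of second reagent the half-life read from Monday's run stretches to 4.42 h, and the same reckoning gives 10.6%; that neighbour flask gives 11.4%.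

The numbers in the tables are calculated with made-up constants; the scatter is artificial.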